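The bicyclo[3.3.1]nonane-2,4,9-trione core is disconnected at C1–C2 and C5–C9. With both bonds cut, neither ring A (C1–C2–C3–C4–C5–C9) nor ring B (C1–C8–C7–C6–C5–C9) survives. The core unfolds into one acyclic chain, C9–C1–C8–C7–C6–C5–C4–C3–C2, with a methyl ester at each end. In one flask the key step folds this chain back. The C5 dienolate of a β-methoxy enoate is acylated by the C9 ester, and the new C9 ketone enolate then attacks the C2 ester through C1. The step exploits the 1,3-dicarbonyl relations C4/C9 across C5 and C2/C9 across C1. It sets both quaternary bridgeheads from C7 and C8, which an enantioselective Ireland–Claisen rearrangement installs.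

Key step: step 12

Numbering used throughout:
- C1 is the bridgehead next to C8.
- C2–C3–C4 is the enolised 1,3-diketone, with the aroyl group on C3.
- C5 is the bridgehead next to C6H2.
- C7 is CH(geranyl), C8 is C(CH3)(homoprenyl) and C9 is the bridging ketone.
- Prenyl is 3-methylbut-2-enyl, homoprenyl is 4-methylpent-3-enyl and geranyl is (2E)-3,7-dimethylocta-2,6-dienyl.

Assumption: the (S,S)-configured boron controller of step 2 is taken to deliver the (2S,3R)-acid 6. Should its facial sense be the opposite, its commercially available (R,R)-antipode is used and nothing else in the route changes.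

Step 1
Reactants: 1 geranyl acetate; 2 geranyl bromide
Product: 4 geranyl (4E)-5,9-dimethyldeca-4,8-dienoate, via lithium enolate of geranyl acetate 3 (not isolated)
Conditions: LDA, THF, −78 °C; then 2, DMPU, −78 → −40 °C
Reagents that add atoms: none
Why: Ester enolate alkylation, in which the kinetic lithium enolate of the acetate should displace the allylic bromide (SN2) below the temperature at which it would undergo its own [3,3] shift; no stereocentre is formed and both E-alkenes stay untouched.

Step 2
Reactants: 4 geranyl (4E)-5,9-dimethyldeca-4,8-dienoate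
Product: 6 (2S,3R)-2-geranyl-3,7-dimethyl-3-vinyloct-6-enoic acid, via Z(O)-boron ketene acetal 5 (not isolated)
Conditions: (1S,2S)-N,N'-bis{[3,5-bis(trifluoromethyl)phenyl]sulfonyl}-1,2-diphenylethane-1,2-diamine, BBr3, CH2Cl2, rt, then evaporation; 4, iPr2NEt, CH2Cl2, −78 °C, then −20 → 4 °C; aqueous work-up
Reagents that add atoms: none
Why: Enantioselective boron-enolate Ireland–Claisen rearrangement, in which iPr2NEt/CH2Cl2 should give the Z(O)-ketene acetal, whose chair transition state with the E-alkene (geranylmethyl and homoprenyl equatorial, methyl axial) fixes the C7/C8 relative configuration, while the C2-symmetric diazaborolidine selects the enolate face and so the absolute configuration.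

Step 3
Reactants: 6 (2S,3R)-2-geranyl-3,7-dimethyl-3-vinyloct-6-enoic acid
Product: 7 (2S,3R)-2-geranyl-3,7-dimethyl-3-vinyloct-6-en-1-ol
Conditions: LiAlH4, Et2O, 0 °C → rt
Reagents that add atoms: none
Why: Hydride reduction of the carboxylic acid to the primary alcohol (the future C6H2), which leaves isolated alkenes and both stereocentres untouched.

Step 4
Reactants: 7 (2S,3R)-2-geranyl-3,7-dimethyl-3-vinyloct-6-en-1-ol
Product: 8 (2S,3R)-2-geranyl-1-iodo-3,7-dimethyl-3-vinyloct-6-ene
Conditions: I2, PPh3, imidazole, CH2Cl2, 0 °C → rt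
Reagents that add atoms: iodine, II
Why: Appel-type iodination through the alkoxyphosphonium salt, which takes place at the primary carbon under neutral conditions, so the alkenes and the neighbouring stereocentre are not affected.

Step 5
Reactants: 8 (2S,3R)-2-geranyl-1-iodo-3,7-dimethyl-3-vinyloct-6-ene
Product: 10 (3R,4S,6E)-4-(iodomethyl)-3,7,11-trimethyl-3-(4-methylpent-3-enyl)dodeca-6,10-dien-1-ol, via B-alkyl-9-BBN adduct 9 (not isolated)
Conditions: 9-BBN, THF, rt; then NaBO3·4H2O, THF/H2O, rt
Reagents that add atoms: sodium perborate, O[B-]1(O)OO[B-](O)(O)OO1.[Na+].[Na+]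
Why: Hydroboration–oxidation, in which 9-BBN should select the only monosubstituted alkene over the three trisubstituted ones and place boron on the terminal carbon (C9), while the mild perborate oxidation spares the alkyl iodide.

Step 6
Reactants: 10 (3R,4S,6E)-4-(iodomethyl)-3,7,11-trimethyl-3-(4-methylpent-3-enyl)dodeca-6,10-dien-1-ol
Product: 11 (3R,4S,6E)-4-(iodomethyl)-3,7,11-trimethyl-3-(4-methylpent-3-enyl)dodeca-6,10-dienoic acid
Conditions: TEMPO (cat.), PhI(OAc)2, MeCN/H2O, rt
Reagents that add atoms: water, O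
Why: Oxoammonium (TEMPO/PhI(OAc)2) oxidation of the primary alcohol through the aldehyde hydrate to the acid, a method that tolerates trisubstituted alkenes and runs slightly acidic, so the carboxylate does not displace the iodide.

Step 7
Reactants: 11 (3R,4S,6E)-4-(iodomethyl)-3,7,11-trimethyl-3-(4-methylpent-3-enyl)dodeca-6,10-dienoic acid
Product: 12 methyl (3R,4S,6E)-4-(iodomethyl)-3,7,11-trimethyl-3-(4-methylpent-3-enyl)dodeca-6,10-dienoate
Conditions: TMSCHN2, toluene/MeOH, 0 °C
Reagents that add atoms: (trimethylsilyl)diazomethane, C[Si](C)(C)C=[N+]=[N-]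
Why: Methyl ester formation with a diazoalkane, chosen because it needs no base and so avoids lactonisation by carboxylate attack on the iodide.

Step 8
Reactants: 12 methyl (3R,4S,6E)-4-(iodomethyl)-3,7,11-trimethyl-3-(4-methylpent-3-enyl)dodeca-6,10-dienoate; 13 prenyl bromide
Product: 15 methyl (3R,4S,6E)-4-(iodomethyl)-3,7,11-trimethyl-2-prenyl-3-(4-methylpent-3-enyl)dodeca-6,10-dienoate (C2 epimers), via lithium enolate of ester 14 (not isolated)
Conditions: LDA, THF, −78 °C; then 13, DMPU, −78 → −40 °C
Reagents that add atoms: none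
Why: Ester enolate alkylation with the fast allylic bromide, which at −78 °C should outrun four-membered ring closure onto the iodide; C1 forms as an epimer mixture, which is harmless because C1 is enolised again in step 12.

Step 9
Reactants: 16 methyl acetoacetate; 13 prenyl bromide
Product: 18 methyl 7-methyl-3-oxooct-6-enoate, via sodium lithium dianion of acetoacetate 17 (not isolated)
Conditions: NaH, THF, 0 °C; n-BuLi, 0 °C; then 13; aq. HCl
Reagents that add atoms: none
Why: γ-Alkylation of a β-keto ester dianion, which reacts only at the more basic terminal carbanion; no stereocentre is formed.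

Step 10
Reactants: 18 methyl 7-methyl-3-oxooct-6-enoate; 15 methyl (3R,4S,6E)-4-(iodomethyl)-3,7,11-trimethyl-2-prenyl-3-(4-methylpent-3-enyl)dodeca-6,10-dienoate
Product: 20 dimethyl (6R,7S)-6-geranyl-7-methyl-7-(4-methylpent-3-enyl)-3-oxo-4,8-diprenylnonanedioate (C4 and C8 epimers), via sodium lithium dianion of keto ester 19 (not isolated)
Conditions: 18, NaH, THF, 0 °C; n-BuLi, 0 °C; then 15, DMPU, 0 °C → rt; aq. HCl
Reagents that add atoms: none
Why: γ-Alkylation of a β-keto ester dianion, in which the γ-carbanion (C5) should displace the primary iodide (C6) while the hindered C9 ester is left alone; C5 forms as an epimer mixture that is made planar again in step 12.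

Step 11
Reactants: 20 dimethyl (6R,7S)-6-geranyl-7-methyl-7-(4-methylpent-3-enyl)-3-oxo-4,8-diprenylnonanedioate
Product: 21 dimethyl (2E,6R,7S)-6-geranyl-3-methoxy-7-methyl-7-(4-methylpent-3-enyl)-4,8-diprenylnon-2-enedioate
Conditions: HC(OMe)3, MeOH, CSA (cat.), 40 °C
Reagents that add atoms: trimethyl orthoformate, COC(OC)OC
Why: Acid-catalysed ketalisation and loss of methanol (enol ether formation) should give the conjugated, thermodynamic E-3-methoxy enoate, which removes the acidic C3 methylene and holds C2 cis to C5, while catalytic CSA leaves the trisubstituted alkenes alone.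

Step 12
Reactants: 21 dimethyl (2E,6R,7S)-6-geranyl-3-methoxy-7-methyl-7-(4-methylpent-3-enyl)-4,8-diprenylnon-2-enedioate
Product: 23 (1R,5S,7R,8S)-7-geranyl-4-methoxy-8-methyl-8-(4-methylpent-3-enyl)-1,5-diprenylbicyclo[3.3.1]non-3-ene-2,9-dione, via monocyclic C9 ketone 22 (not isolated)
Conditions: LDA (2.4 equiv), THF, −78 → 40 °C; aq. NH4Cl
Reagents that add atoms: none
Why: Proposed new method: LDA removes the γ-proton at C5 of the β-methoxy enoate (syn to the ester carbonyl), the dienolate attacks the C9 ester through its γ-carbon [6-(enolexo)-exo-trig, ring B, C1–C8–C7–C6–C5–C9] and loss of methoxide gives ketone 22, whose only α-hydrogen (C1) is removed by the second equivalent of base so that the C1 enolate closes on the C2 ester [6-(enolendo)-exo-trig, ring A, C1–C2–C3–C4–C5–C9]. The closest known reaction types are the domino Dieckmann condensation used for bicyclo[3.3.1]nonane-2,4,9-triones, the γ-acylation of 3-methoxycrotonate dienolates and the second, intramolecular C-acylation of the Effenberger annulation. C5 is set in a chair transition state with the C7 geranyl and C8 homoprenyl groups equatorial and the C8 methyl axial, in which the flat enoate arm should take the axial and the prenyl group the equatorial site, as sp2 groups do on geminally disubstituted cyclohexanes. C1 follows from C5, because the axial arm can reach the planar C1 enolate only from its own face, so the C1 epimer mixture converges. The step needs γ- over α-acylation (α-attack would need an eight-membered ring), C- over O-acylation at C1 (an enol lactone would be reopened by the liberated methoxide, the shielded C-acyl product should not be) and no pyranone formation (C5 is quaternary, so C9 cannot enolise towards it). The E-enoate geometry from step 11 keeps C2 within reach of C1.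

Step 13
Reactants: 24 3-hydroxybenzoic acid
Product: 25 tert-butyldimethylsilyl 3-(tert-butyldimethylsilyloxy)benzoate
Conditions: TBSCl (2.2 equiv), imidazole, DMF, rt
Reagents that add atoms: tert-butyldimethylsilyl chloride, CC(C)(C)[Si](C)(C)Cl
Why: Silylation of phenol and acid under standard imidazole catalysis, giving a phenol protecting group that is inert to lithium amides and vinyllithiums.

Step 14
Reactants: 25 tert-butyldimethylsilyl 3-(tert-butyldimethylsilyloxy)benzoate
Product: 26 3-(tert-butyldimethylsilyloxy)benzoyl chloride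
Conditions: (COCl)2, DMF (cat.), CH2Cl2, 0 °C → rt
Reagents that add atoms: oxalyl chloride, ClC(=O)C(=O)Cl
Why: Direct conversion of a silyl ester into the acid chloride with the Vilsmeier reagent under neutral conditions, which frees no HCl and so keeps the aryl silyl ether.

Step 15
Reactants: 23 (1R,5S,7R,8S)-7-geranyl-4-methoxy-8-methyl-8-(4-methylpent-3-enyl)-1,5-diprenylbicyclo[3.3.1]non-3-ene-2,9-dione; 26 3-(tert-butyldimethylsilyloxy)benzoyl chloride
Product: 28 (1S,5S,7R,8S)-3-[3-(tert-butyldimethylsilyloxy)benzoyl]-7-geranyl-4-methoxy-8-methyl-8-(4-methylpent-3-enyl)-1,5-diprenylbicyclo[3.3.1]non-3-ene-2,9-dione, via C3-lithio vinylogous ester 27 (not isolated)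
Conditions: LiTMP (from TMP, n-BuLi), THF, −78 °C; then 26, −78 → 0 °C
Reagents that add atoms: none
Why: Vinylic lithiation of the vinylogous ester at C3 followed by acylation, a known sequence on this ring system that is unambiguous here because both bridgeheads are quaternary; no stereocentre changes (the C1 descriptor changes by CIP priority only).

Step 16
Reactants: 28 (1S,5S,7R,8S)-3-[3-(tert-butyldimethylsilyloxy)benzoyl]-7-geranyl-4-methoxy-8-methyl-8-(4-methylpent-3-enyl)-1,5-diprenylbicyclo[3.3.1]non-3-ene-2,9-dione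
Product: 29 (1S,5S,7R,8S)-7-geranyl-4-hydroxy-3-(3-hydroxybenzoyl)-8-methyl-8-(4-methylpent-3-enyl)-1,5-diprenylbicyclo[3.3.1]non-3-ene-2,9-dione (target)
Conditions: LiOH, 1,4-dioxane/H2O, 90 °C; then 1 M HCl
Reagents that add atoms: lithium hydroxide, [Li+].[OH-]
Why: Hydroxide addition–elimination at C4 should hydrolyse the vinylogous methyl ester and the same medium cleaves the phenolic silyl ether, while the bridgeheads cannot enolise and C7/C8 carry no acidic hydrogen, so no stereocentre is at risk.

Compound list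
1 | geranyl acetate | CC(=O)OC/C=C(\C)CCC=C(C)C | starting material
2 | geranyl bromide | CC(C)=CCC/C(C)=C/CBr | starting material
3 | lithium enolate of geranyl acetate | [Li]OC(=C)OC/C=C(\C)CCC=C(C)C | intermediate
4 | geranyl (4E)-5,9-dimethyldeca-4,8-dienoate | CC(C)=CCC/C(C)=C/CCC(=O)OC/C=C(\C)CCC=C(C)C | intermediate
5 | Z(O)-boron ketene acetal of 4, boron held in the (4S,5S)-diazaborolidine | CC(C)=CCC/C(C)=C/C/C=C(\OB1N(S(=O)(=O)c2cc(C(F)(F)F)cc(C(F)(F)F)c2)[C@@H](c2ccccc2)[C@H](c2ccccc2)N1S(=O)(=O)c1cc(C(F)(F)F)cc(C(F)(F)F)c1)OC/C=C(\C)CCC=C(C)C | intermediate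
6 | (2S,3R)-2-geranyl-3,7-dimethyl-3-vinyloct-6-enoic acid | CC(C)=CCC/C(C)=C/C[C@@H]([C@](C)(CCC=C(C)C)C=C)C(=O)O | intermediate
7 | (2S,3R)-2-geranyl-3,7-dimethyl-3-vinyloct-6-en-1-ol | CC(C)=CCC/C(C)=C/C[C@@H]([C@](C)(CCC=C(C)C)C=C)CO | intermediate
8 | (2S,3R)-2-geranyl-1-iodo-3,7-dimethyl-3-vinyloct-6-ene | CC(C)=CCC/C(C)=C/C[C@@H]([C@](C)(CCC=C(C)C)C=C)CI | intermediate
9 | B-alkyl-9-BBN adduct of 8 (boron on C9) | CC(C)=CCC/C(C)=C/C[C@@H]([C@](C)(CCC=C(C)C)CCB1C2CCCC1CCC2)CI | intermediate
10 | (3R,4S,6E)-4-(iodomethyl)-3,7,11-trimethyl-3-(4-methylpent-3-enyl)dodeca-6,10-dien-1-ol | CC(C)=CCC/C(C)=C/C[C@@H]([C@](C)(CCC=C(C)C)CCO)CI | intermediate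
11 | (3R,4S,6E)-4-(iodomethyl)-3,7,11-trimethyl-3-(4-methylpent-3-enyl)dodeca-6,10-dienoic acid | CC(C)=CCC/C(C)=C/C[C@@H]([C@](C)(CCC=C(C)C)CC(=O)O)CI | intermediate
12 | methyl ester of 11 | CC(C)=CCC/C(C)=C/C[C@@H]([C@](C)(CCC=C(C)C)CC(=O)OC)CI | intermediate
13 | prenyl bromide (1-bromo-3-methylbut-2-ene) | CC(C)=CCBr | starting material
14 | lithium enolate of ester 12 | CC(C)=CCC/C(C)=C/C[C@@H]([C@](C)(CCC=C(C)C)C=C(OC)O[Li])CI | intermediate
15 | methyl (3R,4S,6E)-4-(iodomethyl)-3,7,11-trimethyl-2-prenyl-3-(4-methylpent-3-enyl)dodeca-6,10-dienoate, C2 epimers | CC(C)=CCC/C(C)=C/C[C@@H]([C@](C)(CCC=C(C)C)C(CC=C(C)C)C(=O)OC)CI | intermediate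
16 | methyl acetoacetate | COC(=O)CC(C)=O | starting material
17 | sodium lithium dianion of methyl acetoacetate | COC(O[Na])=CC(=C)O[Li] | intermediate
18 | methyl 7-methyl-3-oxooct-6-enoate | COC(=O)CC(=O)CCC=C(C)C | intermediate
19 | sodium lithium dianion of 18 | COC(O[Na])=CC(O[Li])=CCC=C(C)C | intermediate
20 | dimethyl (6R,7S)-6-geranyl-7-methyl-7-(4-methylpent-3-enyl)-3-oxo-4,8-diprenylnonanedioate, C4 and C8 epimers | CC(C)=CCC/C(C)=C/C[C@@H]([C@](C)(CCC=C(C)C)C(CC=C(C)C)C(=O)OC)CC(CC=C(C)C)C(=O)CC(=O)OC | intermediate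
21 | dimethyl (2E,6R,7S)-6-geranyl-3-methoxy-7-methyl-7-(4-methylpent-3-enyl)-4,8-diprenylnon-2-enedioate, C4 and C8 epimers | CC(C)=CCC/C(C)=C/C[C@@H]([C@](C)(CCC=C(C)C)C(CC=C(C)C)C(=O)OC)CC(CC=C(C)C)/C(OC)=C\C(=O)OC | intermediate
22 | monocyclic C9 ketone: cyclohexanone (ring B) with C5 (S) bearing prenyl and the axial (E)-1-methoxy-2-(methoxycarbonyl)vinyl arm, C7 (R) geranyl, C8 (S) methyl/homoprenyl, C1 prenyl (epimers) | CC(C)=CCC/C(C)=C/C[C@@H]1C[C@@](CC=C(C)C)(/C(OC)=C\C(=O)OC)C(=O)C(CC=C(C)C)[C@@]1(C)CCC=C(C)C | intermediate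
23 | (1R,5S,7R,8S)-7-geranyl-4-methoxy-8-methyl-8-(4-methylpent-3-enyl)-1,5-diprenylbicyclo[3.3.1]non-3-ene-2,9-dione (geranyl equatorial/exo, C8 methyl axial) | CC(C)=CCC/C(C)=C/C[C@@H]1C[C@]2(CC=C(C)C)C(=O)[C@@](CC=C(C)C)(C(=O)C=C2OC)[C@@]1(C)CCC=C(C)C | intermediate
24 | 3-hydroxybenzoic acid | OC(=O)c1cccc(O)c1 | starting material
25 | tert-butyldimethylsilyl 3-(tert-butyldimethylsilyloxy)benzoate | CC(C)(C)[Si](C)(C)OC(=O)c1cccc(O[Si](C)(C)C(C)(C)C)c1 | intermediate
26 | 3-(tert-butyldimethylsilyloxy)benzoyl chloride | ClC(=O)c1cccc(O[Si](C)(C)C(C)(C)C)c1 | intermediate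
27 | C3-lithio derivative of 23 | CC(C)=CCC/C(C)=C/C[C@@H]1C[C@]2(CC=C(C)C)C(=O)[C@@](CC=C(C)C)(C(=O)C([Li])=C2OC)[C@@]1(C)CCC=C(C)C | intermediate
28 | (1S,5S,7R,8S)-3-[3-(tert-butyldimethylsilyloxy)benzoyl]-7-geranyl-4-methoxy-8-methyl-8-(4-methylpent-3-enyl)-1,5-diprenylbicyclo[3.3.1]non-3-ene-2,9-dione | CC(C)=CCC/C(C)=C/C[C@@H]1C[C@]2(CC=C(C)C)C(=O)[C@@](CC=C(C)C)(C(=O)C(C(=O)c3cccc(O[Si](C)(C)C(C)(C)C)c3)=C2OC)[C@@]1(C)CCC=C(C)C | intermediate
29 | (1S,5S,7R,8S)-7-geranyl-4-hydroxy-3-(3-hydroxybenzoyl)-8-methyl-8-(4-methylpent-3-enyl)-1,5-diprenylbicyclo[3.3.1]non-3-ene-2,9-dione | CC(C)=CCC/C(C)=C/C[C@@H]1C[C@]2(CC=C(C)C)C(=O)[C@@](CC=C(C)C)(C(=O)C(C(=O)c3cccc(O)c3)=C2O)[C@@]1(C)CCC=C(C)C | target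

Total step count: 16. Longest linear sequence: 13 steps (steps 1–8, 10–12, 15 and 16).

Steps most likely to fail

**Step 12 (Proposed new method).**
- What may go wrong:
  - Deprotonation at C1 or at the vinylic C3–H instead of C5 may stall the first acylation.
  - Attack through the wrong dienolate face would place the enoate arm cis to the C7 geranyl group, so that the second ring closes only through a strained conformer or not at all.
  - Attack of methoxide may reopen ring B.
- Fallback: it sets out from 15, comes back at 23 and uses known chemistry only.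
  - Homoprenyl phenyl sulfone F1 (from 5-bromo-2-methylpent-2-ene and sodium benzenesulfinate) is lithiated and alkylated with 15 to the sulfone ester F2.
  - LDA closes ring B by acylation of the sulfonyl carbanion at the C9 ester to the β-keto sulfone F3.
  - SmI2 removes the sulfonyl group to give the 2,6-diprenylcyclohexanone F4.
  - HC(OMe)3 and TsOH convert it into the methyl enol ether F5.
  - An Effenberger annulation with malonyl dichloride, followed by KOH/BnEt3NCl, bridges the two axial α-positions to the free trione F6.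
  - O-methylation and separation of the enol ether regioisomers give 23.

**Step 10.**
- What may go wrong: displacement at the β-branched iodide by the already substituted γ-carbanion may be slow, so that proton transfer from the ester α-position or elimination takes over.
- Fallback: it sets out from 15, comes back at 20 and reverses the order of the two γ-alkylations.
  - The smaller, unsubstituted dianion 17 is alkylated with 15 to the unbranched keto diester F7.
  - A second dianion formation (LDA, −78 °C) and the fast allylic bromide 13 then place the C5 prenyl group, giving 20.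

**Step 2.**
- What may go wrong:
  - The rearrangement onto a trisubstituted alkene terminus may be sluggish.
  - Loss of enolate geometry would erode the C7/C8 relative configuration.
  - Facial selectivity of the controller may be incomplete.
- Fallback: it sets out from 4, comes back at 6 and gives up reagent control.
  - LDA in THF/DMPU with TMSCl gives the Z(O)-silyl ketene acetal F8.
  - Its Ireland–Claisen rearrangement gives the racemate, that is 6 together with the enantiomeric acid F9.
  - Crystallisation of the 1-phenylethylammonium salt F10 (from the amine enantiomer that gives the less soluble salt with 6) and acidification return 6.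

Further compounds
F1 | step 12 | homoprenyl phenyl sulfone | CC(C)=CCCS(=O)(=O)c1ccccc1
F2 | step 12 | sulfone ester | CC(C)=CCC/C(C)=C/C[C@@H]([C@](C)(CCC=C(C)C)C(CC=C(C)C)C(=O)OC)CC(CC=C(C)C)S(=O)(=O)c1ccccc1
F3 | step 12 | β-keto sulfone | CC(C)=CCC/C(C)=C/C[C@@H]1CC(CC=C(C)C)(S(=O)(=O)c2ccccc2)C(=O)C(CC=C(C)C)[C@@]1(C)CCC=C(C)C
F4 | step 12 | 2,6-diprenylcyclohexanone | CC(C)=CCC/C(C)=C/C[C@@H]1CC(CC=C(C)C)C(=O)C(CC=C(C)C)[C@@]1(C)CCC=C(C)C
F5 | step 12 | methyl enol ether | CC(C)=CCC/C(C)=C/C[C@@H]1CC(CC=C(C)C)=C(OC)C(CC=C(C)C)[C@@]1(C)CCC=C(C)C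
F6 | step 12 | free trione | CC(C)=CCC/C(C)=C/C[C@@H]1C[C@]2(CC=C(C)C)C(=O)[C@@](CC=C(C)C)(C(=O)C=C2O)[C@@]1(C)CCC=C(C)C
F7 | step 10 | unbranched keto diester | CC(C)=CCC/C(C)=C/C[C@@H]([C@](C)(CCC=C(C)C)C(CC=C(C)C)C(=O)OC)CCC(=O)CC(=O)OC
F8 | step 2 | Z(O)-silyl ketene acetal | CC(C)=CCC/C(C)=C/C/C=C(\O[Si](C)(C)C)OC/C=C(\C)CCC=C(C)C
F9 | step 2 | enantiomeric acid | CC(C)=CCC/C(C)=C/C[C@H]([C@@](C)(CCC=C(C)C)C=C)C(=O)O
F10 | step 2 | 1-phenylethylammonium salt (the structure does not show the hand of the amine) | CC(C)=CCC/C(C)=C/C[C@@H]([C@](C)(CCC=C(C)C)C=C)C(=O)[O-].CC([NH3+])c1ccccc1
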